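The numbers in the tables were computed for substances that don't exist, and the scatter is random.

**Early split.** Early in ochre, J stands at 95% after 0.833 d, with a third of G fed, so J does not wait for G. I read two routes: X + Z to J, and X + G to Q.

all flasks: X 44 mM
- red: G 52.8 mM (fed, over 2.5 d); Z 37 mM; run made earlier
- ochre: G 52.8 mM (fed, over 2.5 d); Z 140 mM; run made earlier
- west: G 52.8 mM (fed, over 2.5 d); Z 44.0 mM; time 30 d
- south-east: G 52.8 mM; Z 200 mM; everything together at the start; time 30 d

- red (time / d: Q / %, J / %): 2.00: 30, 56; 4.00: 37, 60; 6.00: 40, 61; 8.00: 39, 58; 10.0: 42, 61; 12.0: 41, 61; 15.0: 41, 59
- ochre (time / d: Q / %, J / %): 0.833: 4, 95; 2.50: 0, 96; 4.00: 1, 99; 6.00: 3, 97; 10.0: 3, 98; 12.0: 4, 96; 15.0: 3, 97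

(scatter of a reading: 1.5 percentage points)

- the flask that ends with the higher share of Q in all that became Q or J, or "neither" when 2 percentage points or less lies between them (west / south-east / neither)
- share of Q in all that became Q or J, west
- share of Q in all that became Q or J, south-east

- the numbers in the tables scatter by 1.5 percentage points (one standard deviation)

**The ledger.** I keep the books on X, the limiting reagent in south-east, and count each turnover of X as one draw between the routes, charging one Z to each J and one G to each Q. Between 2.00 d and 6.00 d, red enters 10 percentage points of Q and 5 points of J. On these books, free G averages 60.8% of its charge and free Z 30.4% of its charge. That gives a reading of 0.701 for the selectivity factor, the odds of Q on one draw per unit of G over Z.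

**Closing entries.** South-east has its whole charge present from the start, so I put its odds at 0.185, which enters 15.6% as Q. In west, I carry over red's last entry, 0.702 J per Z charged, which leaves 29.8% as Q. My call is west.

**Forecast.** The forecast, above my figures, says west, with 31% for west and 18% for south-east, adding “A higher order in Z would lower this.”

**The result.** West ends at 33.0% and south-east at 17.7%, so west leads.

    X + G → Q (k = 1.87 /M/h)
    Z + G → E (k = 0.997 /M/h)
    X + Z → J (k = 1.53 /M/h)
    G → L (k = 0.00756 /h)

**The neighbour.** South-east's final share means odds of 0.215, above my 0.185, and so, on my books with G and Z held at their charges, a selectivity factor of 0.813. The neighbour is south-east with Z cut to 1.82 equiv on X. The same draw gives it odds of 0.536, which enters 34.9% as Q. That flask gives 37.8%, above this reckoning.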